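Numbering used throughout: decalin carbons C1–C10 in the drimane sense (C4 carries the gem-dimethyl group, C5 is the ring-fusion CH, C8 the CH(CH3), C9 the alkylidene carbon, C10 the quaternary ring-fusion carbon); C11 is the exocyclic methine; the arene is C1'–C6' with C1' on C11, OH on C2', C3' and C6', H on C4' and CHO on C5'.

## Analysis of the target

The target is a C22 meroterpenoid in which a cis-fused decalin (ring A: C1–C5 and C10; ring B: C5–C10) is joined through an exocyclic trisubstituted alkene C9=C11 to a pentasubstituted benzene (ring C). The decalin has three stereocentres, C5 (R), C8 (S) and C10 (S): H5, the C8 methyl and the C10 methyl lie on the same face, so the fusion is cis and the two methyls are 1,3-cis across C9. The alkene is E, with the arene on the C8 side and away from quaternary C10. Ring C is a hydroxyquinol aldehyde: OH at C2', C3' and C6', CHO at C5', H at C4'. The sensitive points are the electron-rich triol (air oxidation to a quinone), the aldehyde, and the ortho-hydroxystyrene, which under acid protonates at C11 so that C9 is captured by a neighbouring phenol oxygen or the alkene slips into ring B. The hard part is the junction: C9 lies between quaternary C10 and tertiary C8, C1' lies between two oxygens, and the alkene geometry has to be fixed between them. The strategy rests on C1' sitting between the meta-related oxygens at C2' and C6', the pattern produced when a vinylketene and a silyl ynol ether merge into a benzene ring, so ring C can be grown onto a decalin alkyne instead of being coupled to C9 or C11.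

## Retrosynthetic reasoning

**Arene deprotection and oxidation level (35 back to 31).** The O–allyl bond at C3' is cut last (35 from 34), the O–Si bond at C6' before it (34 from 33), and the C5' aldehyde is traced through benzylic alcohol 32 to the methyl ester of 31. The two protecting groups are chosen so that each leaves under near-neutral conditions, since the ortho-hydroxystyrene tolerates neither Lewis acid nor oxidant. The forward steps must keep the hydroxyquinol masked until the final operation.

**Ring C (31 back to 18 and 26).** Three bonds are cut, C1'–C2', C5'–C6' and C2'–C3', which divides ring C into a two-carbon piece (C1' and C6' of silyl ynol ether 18) and a four-carbon piece (C2'–C5' of diazo ketoester 26). Cutting here and not at C11–C1' or C9=C11 puts the congested bond C11–C1' inside a building block, where C1' is an unhindered sp carbon. It also delivers all five ring substituents in one step. The forward reaction must generate a vinylketene from 26, join it to 18 with the correct orientation, and leave the C9=C11 geometry untouched.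

**Siloxyalkyne (18 back to 15, then 11 and 12).** The alkyne carbon C1' is removed from between C11 and the carboxyl carbon, which leads back to unsaturated ester 15 by an ester-to-ynolate homologation. The C9=C11 bond of 15 is then cut to ketone 11 and silyl acetate 12. This fixes the alkene geometry at a stage where only a small ester group, not an arene, has to be placed beside C8. The forward olefination must attack a carbonyl flanked by C8 and C10 and favour the E isomer.

**Decalone (11 back to 1 and 4).** C8 is set last, by saturating the C7=C8 bond of enone 9 and equilibrating, because the wanted epimer carries an equatorial methyl. The C1–C10 bond of 9 is cut to iodide 7: an intramolecular enolate alkylation creates quaternary C10 and enforces the cis fusion. Iodide 7 comes through alcohol 6 and aldehyde 5, in which the C3–C4 bond is cut to 6-methylcarvone 3 and acrolein 4. The isopropenyl carbon of carvone 1 thus becomes C4 with its two methyls, and the carvone stereocentre becomes C5. The forward sequence must add a three-carbon chain to a tertiary carbon and then close ring A onto C10 from the face of that chain.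

**Diazo ketoester (26 back to 19, 20 and 23).** The diazo group is removed (25), the C–C bond between the ketone carbon and the malonate carbon is cut (acid 22 and malonate half-ester 23), and the enol ether C–O bond is cut (propiolate 19 and allyl alcohol 20). This places the allyl group on what becomes the C3' oxygen from the start.

## Alternatives that were turned down

**Alternative 1:** C4–C5 and C9–C10 are disconnected to the open-chain Z-dienyne A1, which already carries the arene on its alkyne. In the forward step acid protonates C3, the Z C5=C10 alkene closes ring A onto C4, and the alkyne closes ring B at C10. Water then captures the vinyl cation to give the C11 aryl ketone A2.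
- For it: two rings, quaternary C10, the cis fusion and the terpene–arene link arise in one step. In bonds formed per step it is stronger than the chosen route, which needs six steps for the decalone alone.
- Against it: the only stereocentre of A1 is C8, several atoms from the reacting alkenes, and it would have to dictate the face of the whole bicyclisation. A Z trisubstituted alkene folds through a more strained arrangement than its E isomer, so stepwise closure and partial loss of the cis fusion are likely. The electron-rich aryl ring sits next to the vinyl cation and can close onto it.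
- Further against it: A2 has C11 as a ketone and C9 as CH. The alkene would still have to be made by reduction and dehydration, conditions that move it into ring B, and three methyl ethers would then have to be cleaved on an acid-sensitive ortho-hydroxystyrene.
- Comparison: the chosen strategy sets C5, C8 and C10 on rings where geometry and thermodynamics decide, fixes the alkene before the arene exists, and frees the phenols under neutral conditions. It gives up the brevity of a single skeleton-forming step.

**Alternative 2:** Ring A is cut at C1–C10 and C4–C5 into quinone A3 and diene A4. In the forward step a Lewis acid, achiral or chiral, promotes a Diels–Alder reaction in which the gem-dimethyl terminus of A4 bonds to C5 and the methyl-bearing quinone carbon becomes C10, giving the cis-fused enedione A5.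
- For it: one step from two cheap achiral compounds, cis fusion guaranteed by suprafacial addition, and catalytic enantiocontrol available. For ring A and C10 it is clearly stronger than the five steps spent here on ring A.
- Against it: the diene terminus carries a cis methyl, which disfavours the s-cis conformer. A5 has a C6 carbonyl and a C2=C3 alkene to remove and two ring B carbonyls to tell apart.
- Decisive point: the key step leaves the real problem untouched. A benzyl-type nucleophile bearing two ortho oxygens would have to add to the C9 carbonyl between C8 and quaternary C10 and then be dehydrated toward C11 and not toward C8.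
- Comparison: the chosen strategy uses more steps on the decalin, but they end in a small alkyne handle at C11, so the crowded aryl–alkene junction is made by ring construction and not by addition to C9.

**Alternative 3:** C11–C1' and O–C2' are cut into aryne precursor A6 and decalin aldehyde A7. In the forward step a fluoride source releases the aryne, which adds across the C=O of A7 with oxygen to C2' and carbon to C1', steered by the C6' methoxy group. The benzoxete opens to an ortho-quinone methide, which takes the C9 hydrogen to give ortho-hydroxystyrene A8.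
- For it: it is highly convergent and nearly neutral, the alkene and the aryl bond appear together, and the arene is bought, not built. On convergence and mildness it is equal to or better than the chosen route.
- Against it: A7 is a neopentyl-type aldehyde, so its [2+2] addition must compete with aryne self-reaction. The ortho-quinone methide can be trapped by a second aryne or aldehyde as easily as it undergoes the hydrogen shift, and that shift sets the alkene geometry with no controlling element.
- Further against it: A8 lacks the C3' oxygen and the C5' carbon. A phenol ortho-oxidation (the step most likely to trigger spirocyclisation onto C9), a bromine-to-formyl exchange and a methyl ether cleavage would all remain.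
- Comparison: the chosen strategy installs the C2', C3' and C6' oxygens and the C5' carbon in the ring-forming step. The price is building the arene from two fragments and a photochemical step.

Key step: step 13

Assumption: the C3' oxygen is carried through the benzannulation as an allyl ether, because an aryl methyl ether at that position could only be cleaved with Lewis acid or hot thiolate, which the ortho-hydroxystyrene and the aldehyde would not survive, whereas the allyl ether leaves with zerovalent palladium under neutral conditions.

## Route

**Step 1**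
Reactants: 1 (S)-carvone
Product: 3 (5S)-2,6-dimethyl-5-(prop-1-en-2-yl)cyclohex-2-en-1-one (6-methylcarvone; both C6 epimers), via lithium dienolate 2 (not isolated)
Conditions: LiN(i-Pr)2, THF, −78 °C; MeI, −78 → 0 °C
Reagents that add atoms: iodomethane, CI
Why: Kinetic deprotonation of the enone at its only α′ position (the future C10) gives cross-conjugated dienolate 2, and SN2 methylation installs the C10 methyl (kinetic enolate alkylation); the configuration at this carbon does not matter because it is enolised again in step 5.

**Step 2**
Reactants: 3 6-methylcarvone; 4 acrolein (prop-2-enal)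
Product: 5 4-[(1S)-2,4-dimethyl-3-oxocyclohex-4-en-1-yl]-4-methylpentanal
Conditions: Fe(acac)3 (cat.), PhSiH3, EtOH/ethylene glycol, 60 °C
Reagents that add atoms: none
Why: Hydrogen-atom transfer from an iron hydride to the electron-neutral isopropenyl group gives the tertiary C4 radical, which adds to acrolein (Giese addition) and is reduced and protonated; this forms C3–C4 and the gem-dimethyl quaternary centre, while the conjugated enone alkene is a poor hydrogen-atom acceptor and is too close to the radical to trap it.

**Step 3**
Reactants: 5 keto aldehyde
Product: 6 (5S)-5-(5-hydroxy-2-methylpentan-2-yl)-2,6-dimethylcyclohex-2-en-1-one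
Conditions: NaBH4, MeOH/CH2Cl2, −78 °C
Reagents that add atoms: none
Why: Chemoselective borohydride reduction: at low temperature the unhindered aldehyde is reduced much faster than the conjugated ketone, which is also shielded by its two α substituents.

**Step 4**
Reactants: 6 hydroxy enone
Product: 7 (5S)-5-(5-iodo-2-methylpentan-2-yl)-2,6-dimethylcyclohex-2-en-1-one
Conditions: I2, PPh3, imidazole, CH2Cl2, 0 °C → rt
Reagents that add atoms: iodine, II
Why: Appel-type iodination turns the primary alcohol into the iodide by SN2 displacement of the oxyphosphonium group; no base strong enough to enolise the ketone is present.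

**Step 5**
Reactants: 7 iodo enone
Product: 9 (4aR,8aS)-2,5,5,8a-tetramethyl-4a,5,6,7,8,8a-hexahydronaphthalen-1(4H)-one (cis-fused), via lithium enolate 8 (not isolated)
Conditions: LiN(i-Pr)2, THF, −78 °C; then DMPU, −78 → 0 °C
Reagents that add atoms: none
Why: Intramolecular enolate C-alkylation (6-exo-tet) forms C1–C10 and the quaternary C10; the chain can only reach C10 perpendicular to the enolate plane from the face that carries C4, and allylic strain with the C10 methyl already pushes the C5 substituent pseudo-axial, so C1 and C4 end cis and the C10 methyl lands on the face of H5 (cis fusion).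

**Step 6**
Reactants: 9 cis-fused enone
Product: 11 (2S,4aR,8aS)-2,5,5,8a-tetramethyloctahydronaphthalen-1(2H)-one, via 8-epi ketone 10 (not isolated)
Conditions: H2 (1 atm), Pd/C, EtOAc, rt; then NaOMe, MeOH, rt
Reagents that add atoms: none
Why: Heterogeneous hydrogenation saturates C7=C8, with hydrogen expected from the convex face to give mainly epimer 10; methoxide then equilibrates C8 through the enolate to the equatorial methyl, which is cis-1,3 to the equatorial C10 methyl in the chair that keeps C1 axial on ring B, whereas the epimer would place its methyl syn-axial to C1, so C8 is set under thermodynamic control.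

**Step 7**
Reactants: 11 cis-decalone; 12 ethyl 2-(trimethylsilyl)acetate
Product: 15 ethyl (2E)-2-[(2S,4aR,8aS)-2,5,5,8a-tetramethyloctahydronaphthalen-1(2H)-ylidene]acetate, via ester enolate 13 (not isolated), via silyl alkoxide 14 (not isolated)
Conditions: LiN(i-Pr)2, THF, −78 °C (12); then 11, −78 °C → rt
Reagents that add atoms: none
Why: Peterson olefination: the small, reactive α-silyl ester enolate 13 adds to the hindered carbonyl and alkoxide 14 loses lithium trimethylsilanolate to form C9=C11; the E isomer should predominate because the ester-bearing carbon turns away from quaternary C10, and any enolisation of 11 is harmless since 11 is already the stable C8 epimer.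

**Step 8**
Reactants: 15 unsaturated ester
Product: 18 {[(3E)-3-[(2S,4aR,8aS)-2,5,5,8a-tetramethyloctahydronaphthalen-1(2H)-ylidene]prop-1-yn-1-yl]oxy}tri(propan-2-yl)silane, via dibromo enolate 16 (not isolated), via lithium ynolate 17 (not isolated)
Conditions: CH2Br2, lithium 2,2,6,6-tetramethylpiperidide, THF, −78 °C; LiN(SiMe3)2; n-BuLi, −78 → 0 °C; i-Pr3SiOTf, −78 °C → rt
Reagents that add atoms: dibromomethane, BrCBr; triisopropylsilyl trifluoromethanesulfonate, CC(C)[Si](OS(=O)(=O)C(F)(F)F)(C(C)C)C(C)C
Why: Kowalski ester homologation: dibromomethyllithium adds to the ester, collapse and enolisation give 16, bromine–lithium exchange triggers a 1,2-shift of the alkenyl group with retention of its geometry to ynolate 17, and the bulky silyl triflate silylates oxygen to give the silyl ynol ether; the ester carbonyl is unhindered and the carbenoid is formed before it meets the ester, so the C8 hydrogen is not exposed to free amide base.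

**Step 9**
Reactants: 19 methyl propiolate; 20 allyl alcohol (prop-2-en-1-ol)
Product: 21 methyl (2E)-3-(prop-2-en-1-yloxy)prop-2-enoate
Conditions: DABCO (cat.), CH2Cl2, 0 °C → rt
Reagents that add atoms: none
Why: Amine-catalysed oxa-Michael addition of the alcohol to the ynoate gives the E β-alkoxyacrylate.

**Step 10**
Reactants: 21 β-allyloxy acrylate
Product: 22 (2E)-3-(prop-2-en-1-yloxy)prop-2-enoic acid
Conditions: LiOH, THF/H2O, 0 °C → rt; then aq. HCl to pH 3, 0 °C
Reagents that add atoms: lithium hydroxide, [Li+].[OH-]
Why: Saponification at the acyl carbon; the vinylogous carbonate is stable to cold hydroxide and to brief cold acidification.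

**Step 11**
Reactants: 22 β-allyloxy acrylic acid; 23 potassium methyl malonate
Product: 25 methyl (4E)-3-oxo-5-(prop-2-en-1-yloxy)pent-4-enoate, via acid chloride 24 (not isolated)
Conditions: (COCl)2, DMF (cat.), CH2Cl2, 0 °C → rt; then 23, MgCl2, Et3N, MeCN, 0 °C → rt; aq. HCl work-up
Reagents that add atoms: none
Why: Decarboxylative Claisen-type acylation: the magnesium-chelated malonate half-ester is C-acylated by acid chloride 24 at the acyl carbon, which is far more electrophilic than the β-alkoxy carbon, and the acyl malonate loses CO2 on acidification.

**Step 12**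
Reactants: 25 β-keto ester
Product: 26 methyl (4E)-2-diazo-3-oxo-5-(prop-2-en-1-yloxy)pent-4-enoate
Conditions: 4-acetamidobenzenesulfonyl azide, Et3N, MeCN, 0 °C → rt
Reagents that add atoms: 4-acetamidobenzenesulfonyl azide, CC(=O)Nc1ccc(cc1)S(=O)(=O)N=[N+]=[N-]
Why: Regitz diazo transfer to the doubly activated methylene; the mild amine base leaves the enol ether untouched.

**Step 13**
Reactants: 18 decalin silyl ynol ether; 26 diazo ketoester
Product: 31 methyl 4-hydroxy-5-(prop-2-en-1-yloxy)-3-{(E)-[(2S,4aR,8aS)-2,5,5,8a-tetramethyloctahydronaphthalen-1(2H)-ylidene]methyl}-2-{[tri(propan-2-yl)silyl]oxy}benzoate, via vinylketene 27 (not isolated), via cyclobutenone 28 (not isolated), via dienylketene 29 (not isolated), via cyclohexadienone 30 (not isolated)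
Conditions: hν (300 nm, Pyrex), ClCH2CH2Cl, rt; then 80 °C
Reagents that add atoms: none
Why: Irradiation expels nitrogen from 26 and the alkenyl group migrates to the diazo carbon (photochemical Wolff rearrangement; the ester alkoxy group is the poorer migrating group), which gives the ester-substituted vinylketene 27. The ketene C=C then adds to the electron-rich alkyne of 18 in a [2+2] cycloaddition, the nucleophilic alkyne carbon C1' bonding to the ketene carbonyl carbon C2' and the oxygen-bearing C6' bonding to C5', to give cyclobutenone 28. On warming, 28 opens by conrotatory 4π cleavage of its C2'–C5' bond to dienylketene 29, and the isomer with the alkoxyvinyl group cis to the ketene closes ring C by disrotatory 6π electrocyclisation (C2'–C3'); cyclohexadienone 30 then tautomerises irreversibly to phenol 31. The ring opening is reversible, so a dienylketene of the wrong geometry can return through 28. The closest known reaction type is the Danheiser benzannulation of a vinylketene from a photolysed unsaturated diazo ketone with a silyl ynol ether, which gives resorcinol monosilyl ethers with the alkyne substituent between the two oxygens. No stereocentre is created, since C5' of 28 and C3' of 30 are transient sp3 carbons that end aromatic. The step needs regioselectivity in the [2+2] event, secured by the polarisation of the ynol ether against the ketene, and chemoselectivity for the alkyne over the C9=C11 and allyl alkenes, secured by the much higher nucleophilicity of the ynol ether. It also needs the E alkene to survive, for which Pyrex-filtered light and short exposure are chosen so that the arene product absorbs little.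

**Step 14**
Reactants: 31 benzannulation product
Product: 32 [4-hydroxy-5-(prop-2-en-1-yloxy)-3-{(E)-[(2S,4aR,8aS)-2,5,5,8a-tetramethyloctahydronaphthalen-1(2H)-ylidene]methyl}-2-{[tri(propan-2-yl)silyl]oxy}phenyl]methanol
Conditions: i-Bu2AlH, CH2Cl2, −78 → 0 °C; aq. potassium sodium tartrate
Reagents that add atoms: none
Why: Hydride reduction of the aryl ester to the benzylic alcohol; the free phenol is merely deprotonated, and the silyl ether, the allyl ether and the alkene are inert to the aluminium hydride.

**Step 15**
Reactants: 32 benzylic alcohol
Product: 33 4-hydroxy-5-(prop-2-en-1-yloxy)-3-{(E)-[(2S,4aR,8aS)-2,5,5,8a-tetramethyloctahydronaphthalen-1(2H)-ylidene]methyl}-2-{[tri(propan-2-yl)silyl]oxy}benzaldehyde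
Conditions: MnO2, CH2Cl2, rt
Reagents that add atoms: none
Why: Selective benzylic oxidation on the MnO2 surface stops at the aldehyde and is neutral, so the styrene and the phenol are not touched.

**Step 16**
Reactants: 33 silyl-protected aldehyde
Product: 34 2,4-dihydroxy-5-(prop-2-en-1-yloxy)-3-{(E)-[(2S,4aR,8aS)-2,5,5,8a-tetramethyloctahydronaphthalen-1(2H)-ylidene]methyl}benzaldehyde
Conditions: Bu4NF, AcOH, THF, 0 °C
Reagents that add atoms: none
Why: Fluoride cleavage of the aryl silyl ether, made easy by the ortho aldehyde, which stabilises the phenoxide; acetic acid buffers the medium so that no strongly basic phenoxide solution is exposed to air.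

**Step 17**
Reactants: 34 allyl ether
Product: 35 2,4,5-trihydroxy-3-{(E)-[(2S,4aR,8aS)-2,5,5,8a-tetramethyloctahydronaphthalen-1(2H)-ylidene]methyl}benzaldehyde (target)
Conditions: Pd(PPh3)4 (cat.), morpholine, degassed THF, rt
Reagents that add atoms: none
Why: Tsuji–Trost-type deallylation: zerovalent palladium ionises the aryl allyl ether to a π-allyl complex and the phenoxide, and morpholine takes up the allyl group; the conditions are neutral and non-oxidising, so the hydroxyquinol, the aldehyde and the trisubstituted alkene survive.

## Compound list

1 | (S)-carvone, (5S)-2-methyl-5-(prop-1-en-2-yl)cyclohex-2-en-1-one | CC1=CC[C@@H](CC1=O)C(=C)C | starting material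
2 | lithium cross-conjugated dienolate of 1 (enolate toward the α′ carbon, stereocentre unchanged) | CC1=CC[C@@H](C=C1[O-])C(C)=C.[Li+] | intermediate (not isolated)
3 | (5S)-2,6-dimethyl-5-(prop-1-en-2-yl)cyclohex-2-en-1-one, both C6 epimers | CC1=CC[C@@H](C(C)C1=O)C(C)=C | intermediate
4 | acrolein (prop-2-enal) | C=CC=O | starting material
5 | 4-[(1S)-2,4-dimethyl-3-oxocyclohex-4-en-1-yl]-4-methylpentanal | CC1=CC[C@@H](C(C)C1=O)C(C)(C)CCC=O | intermediate
6 | (5S)-5-(5-hydroxy-2-methylpentan-2-yl)-2,6-dimethylcyclohex-2-en-1-one | CC1=CC[C@@H](C(C)C1=O)C(C)(C)CCCO | intermediate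
7 | (5S)-5-(5-iodo-2-methylpentan-2-yl)-2,6-dimethylcyclohex-2-en-1-one | CC1=CC[C@@H](C(C)C1=O)C(C)(C)CCCI | intermediate
8 | lithium dienolate of 7 (enolate C9=C10, C5 unchanged) | CC1=CC[C@@H](C(C)=C1[O-])C(C)(C)CCCI.[Li+] | intermediate (not isolated)
9 | (4aR,8aS)-2,5,5,8a-tetramethyl-4a,5,6,7,8,8a-hexahydronaphthalen-1(4H)-one, cis-fused | CC1=CC[C@@H]2C(C)(C)CCC[C@]2(C)C1=O | intermediate
10 | (2R,4aR,8aS)-2,5,5,8a-tetramethyloctahydronaphthalen-1(2H)-one (C8 epimer of 11) | C[C@@H]1CC[C@@H]2C(C)(C)CCC[C@]2(C)C1=O | intermediate (not isolated)
11 | (2S,4aR,8aS)-2,5,5,8a-tetramethyloctahydronaphthalen-1(2H)-one, cis-fused | C[C@H]1CC[C@@H]2C(C)(C)CCC[C@]2(C)C1=O | intermediate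
12 | ethyl 2-(trimethylsilyl)acetate | CCOC(=O)C[Si](C)(C)C | starting material
13 | lithium enolate of 12 | CCOC([O-])=C[Si](C)(C)C.[Li+] | intermediate (not isolated)
14 | lithium alkoxide from addition of 13 to C9 of 11 (β-silyl alkoxide, new centres unassigned) | C[C@H]1CC[C@@H]2C(C)(C)CCC[C@]2(C)C1([O-])C([Si](C)(C)C)C(=O)OCC.[Li+] | intermediate (not isolated)
15 | ethyl (2E)-2-[(2S,4aR,8aS)-2,5,5,8a-tetramethyloctahydronaphthalen-1(2H)-ylidene]acetate | C[C@H]1CC[C@@H]2C(C)(C)CCC[C@]2(C)/C1=C/C(=O)OCC | intermediate
16 | lithium enolate of the dibromomethyl ketone derived from 15 | C[C@H]1CC[C@@H]2C(C)(C)CCC[C@]2(C)/C1=C/C([O-])=C(Br)Br.[Li+] | intermediate (not isolated)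
17 | lithium (3E)-3-(decalinylidene)prop-1-yn-1-olate (ynolate, decalin as in 15) | C[C@H]1CC[C@@H]2C(C)(C)CCC[C@]2(C)/C1=C/C#C[O-].[Li+] | intermediate (not isolated)
18 | {[(3E)-3-[(2S,4aR,8aS)-2,5,5,8a-tetramethyloctahydronaphthalen-1(2H)-ylidene]prop-1-yn-1-yl]oxy}tri(propan-2-yl)silane | C[C@H]1CC[C@@H]2C(C)(C)CCC[C@]2(C)/C1=C/C#CO[Si](C(C)C)(C(C)C)C(C)C | intermediate
19 | methyl propiolate | C#CC(=O)OC | starting material
20 | allyl alcohol (prop-2-en-1-ol) | C=CCO | starting material
21 | methyl (2E)-3-(prop-2-en-1-yloxy)prop-2-enoate | C=CCO/C=C/C(=O)OC | intermediate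
22 | (2E)-3-(prop-2-en-1-yloxy)prop-2-enoic acid | C=CCO/C=C/C(=O)O | intermediate
23 | potassium methyl malonate (potassium 3-methoxy-3-oxopropanoate) | [K+].[O-]C(=O)CC(=O)OC | starting material
24 | (2E)-3-(prop-2-en-1-yloxy)prop-2-enoyl chloride | C=CCO/C=C/C(Cl)=O | intermediate (not isolated)
25 | methyl (4E)-3-oxo-5-(prop-2-en-1-yloxy)pent-4-enoate | C=CCO/C=C/C(=O)CC(=O)OC | intermediate
26 | methyl (4E)-2-diazo-3-oxo-5-(prop-2-en-1-yloxy)pent-4-enoate | C=CCO/C=C/C(=O)C(=[N+]=[N-])C(=O)OC | intermediate
27 | methyl (3E)-2-(oxomethylidene)-4-(prop-2-en-1-yloxy)but-3-enoate (vinylketene) | C=CCO/C=C/C(=C=O)C(=O)OC | intermediate (not isolated)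
28 | methyl 1-[(E)-2-(prop-2-en-1-yloxy)ethenyl]-2-oxo-3-{(E)-[decalinylidene]methyl}-4-{[tri(propan-2-yl)silyl]oxy}cyclobut-3-ene-1-carboxylate (decalin as in 18, ring sp3 carbon unassigned) | C[C@H]1CC[C@@H]2C(C)(C)CCC[C@]2(C)/C1=C/C3=C(O[Si](C(C)C)(C(C)C)C(C)C)C(C(=O)OC)(/C=C/OCC=C)C3=O | intermediate (not isolated)
29 | dienylketene from ring opening of 28, alkoxyvinyl group cis to the ketene-bearing carbon | C[C@H]1CC[C@@H]2C(C)(C)CCC[C@]2(C)/C1=C/C(=C=O)/C(O[Si](C(C)C)(C(C)C)C(C)C)=C(C(=O)OC)\C=C\OCC=C | intermediate (not isolated)
30 | methyl 4-oxo-3-(prop-2-en-1-yloxy)-5-{(E)-[decalinylidene]methyl}-6-{[tri(propan-2-yl)silyl]oxy}cyclohexa-1,5-diene-1-carboxylate (decalin as in 18, ring sp3 carbon unassigned) | C[C@H]1CC[C@@H]2C(C)(C)CCC[C@]2(C)/C1=C/C3=C(O[Si](C(C)C)(C(C)C)C(C)C)C(C(=O)OC)=CC(OCC=C)C3=O | intermediate (not isolated)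
31 | methyl 4-hydroxy-5-(prop-2-en-1-yloxy)-3-{(E)-[(2S,4aR,8aS)-2,5,5,8a-tetramethyloctahydronaphthalen-1(2H)-ylidene]methyl}-2-{[tri(propan-2-yl)silyl]oxy}benzoate | C[C@H]1CC[C@@H]2C(C)(C)CCC[C@]2(C)/C1=C/c1c(O)c(OCC=C)cc(C(=O)OC)c1O[Si](C(C)C)(C(C)C)C(C)C | intermediate
32 | [4-hydroxy-5-(prop-2-en-1-yloxy)-3-{(E)-[(2S,4aR,8aS)-2,5,5,8a-tetramethyloctahydronaphthalen-1(2H)-ylidene]methyl}-2-{[tri(propan-2-yl)silyl]oxy}phenyl]methanol | C[C@H]1CC[C@@H]2C(C)(C)CCC[C@]2(C)/C1=C/c1c(O)c(OCC=C)cc(CO)c1O[Si](C(C)C)(C(C)C)C(C)C | intermediate
33 | 4-hydroxy-5-(prop-2-en-1-yloxy)-3-{(E)-[(2S,4aR,8aS)-2,5,5,8a-tetramethyloctahydronaphthalen-1(2H)-ylidene]methyl}-2-{[tri(propan-2-yl)silyl]oxy}benzaldehyde | C[C@H]1CC[C@@H]2C(C)(C)CCC[C@]2(C)/C1=C/c1c(O)c(OCC=C)cc(C=O)c1O[Si](C(C)C)(C(C)C)C(C)C | intermediate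
34 | 2,4-dihydroxy-5-(prop-2-en-1-yloxy)-3-{(E)-[(2S,4aR,8aS)-2,5,5,8a-tetramethyloctahydronaphthalen-1(2H)-ylidene]methyl}benzaldehyde | C[C@H]1CC[C@@H]2C(C)(C)CCC[C@]2(C)/C1=C/c1c(O)c(OCC=C)cc(C=O)c1O | intermediate
35 | 2,4,5-trihydroxy-3-{(E)-[(2S,4aR,8aS)-2,5,5,8a-tetramethyloctahydronaphthalen-1(2H)-ylidene]methyl}benzaldehyde | C[C@H]1CC[C@@H]2C(C)(C)CCC[C@]2(C)/C1=C/c1c(O)c(O)cc(C=O)c1O | target

## Step count and least certain steps

Total: 17 steps. Longest linear sequence: 13 steps from 1 (steps 1–8, 13–17); the diazo ketoester branch is 4 steps (steps 9–12).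

**Step 13 (key step).** Two processes are most likely to lower its efficiency.
- The dienylketene 29 can be diverted: the isomer with the ester cis to the ketene can close through the ester carbonyl oxygen, and the acceptor-substituted ketene 27 can dimerise or acylate the product phenol before it meets the hindered alkyne.
- The C9=C11 alkene can photo-isomerise once the light-absorbing arene has formed.

The fallback removes the ester from the ketene and brings in the C5' carbon later. It sets out from acid 22 through its chloride 24, which with diazomethane should give (3E)-1-diazo-4-(prop-2-en-1-yloxy)but-3-en-2-one F1, a plain unsaturated diazo ketone of the kind this benzannulation normally uses. Photolysis of F1 with 18 and warming should give the resorcinol monosilyl ether 6-(prop-2-en-1-yloxy)-2-{(E)-[decalinylidene]methyl}-3-{[tri(propan-2-yl)silyl]oxy}phenol F2. Bu4NF should free the diol 4-(prop-2-en-1-yloxy)-2-{(E)-[decalinylidene]methyl}benzene-1,3-diol F3. Magnesium-mediated ortho-formylation (MgCl2, Et3N, paraformaldehyde) can then only enter C5', the single free position ortho to a phenol, and comes back to the route at 34.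

**Step 7.** The ester enolate may act as a base and enolise the hindered ketone instead of adding to it, and the elimination may show poor discrimination between the two alkene geometries, because in the preferred chair both C8 and C10 present an equatorial methyl toward C11. Isomers would be separated at 15. The fallback sets out from 11: lithium ethoxyacetylide, a small and weakly basic nucleophile, should add to C9 to give the carbinol 1-(ethoxyethynyl)-2,5,5,8a-tetramethyldecahydronaphthalen-1-ol F4. A Sc(OTf)3-catalysed Meyer–Schuster rearrangement in the presence of ethanol converts F4 into the unsaturated ethyl ester under equilibrating conditions and comes back at 15.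

**Step 8.** The strong bases of the homologation may deprotonate the allylic C8 hydrogen of the enoate, or butyllithium may attack the conjugated system, before the rearrangement to the ynolate is complete. The fallback sets out from 15 and avoids carbenoid chemistry:
- i-Bu2AlH should give the allylic alcohol (2E)-2-(decalinylidene)ethanol F5.
- MnO2 should give the enal (2E)-2-(decalinylidene)acetaldehyde F6.
- Lithiated (trimethylsilyl)diazomethane (Colvin rearrangement) should give the terminal enyne (E)-1-(prop-2-yn-1-ylidene)-2,5,5,8a-tetramethyldecahydronaphthalene F7.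
- Deprotonation of F7 with LiN(SiMe3)2, oxidation of the acetylide with lithium tert-butyl peroxide to the same ynolate 17 and silylation with i-Pr3SiOTf come back at 18.

**Step 2.** Acrolein may be consumed by reduction or oligomerisation under the silane conditions, and the aldehyde product may be partly reduced or acetalised in the alcohol solvent. The fallback sets out from 3 and uses methyl acrylate as the acceptor, which should give methyl 4-[(1S)-2,4-dimethyl-3-oxocyclohex-4-en-1-yl]-4-methylpentanoate F8. LiAlH4 reduces both carbonyl groups to the diol (5S)-5-(5-hydroxy-2-methylpentan-2-yl)-2,6-dimethylcyclohex-2-en-1-ol F9. MnO2 reoxidises only the allylic alcohol and comes back at 6.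

## Further compounds

F1 | step 13 | (3E)-1-diazo-4-(prop-2-en-1-yloxy)but-3-en-2-one | C=CCO/C=C/C(=O)C=[N+]=[N-]
F2 | step 13 | 6-(prop-2-en-1-yloxy)-2-{(E)-[(2S,4aR,8aS)-2,5,5,8a-tetramethyloctahydronaphthalen-1(2H)-ylidene]methyl}-3-{[tri(propan-2-yl)silyl]oxy}phenol | C[C@H]1CC[C@@H]2C(C)(C)CCC[C@]2(C)/C1=C/c1c(O)c(OCC=C)ccc1O[Si](C(C)C)(C(C)C)C(C)C
F3 | step 13 | 4-(prop-2-en-1-yloxy)-2-{(E)-[(2S,4aR,8aS)-2,5,5,8a-tetramethyloctahydronaphthalen-1(2H)-ylidene]methyl}benzene-1,3-diol | C[C@H]1CC[C@@H]2C(C)(C)CCC[C@]2(C)/C1=C/c1c(O)c(OCC=C)ccc1O
F4 | step 7 | (2S,4aR,8aS)-1-(ethoxyethynyl)-2,5,5,8a-tetramethyldecahydronaphthalen-1-ol (C9 unassigned) | C[C@H]1CC[C@@H]2C(C)(C)CCC[C@]2(C)C1(O)C#COCC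
F5 | step 8 | (2E)-2-[(2S,4aR,8aS)-2,5,5,8a-tetramethyloctahydronaphthalen-1(2H)-ylidene]ethanol | C[C@H]1CC[C@@H]2C(C)(C)CCC[C@]2(C)/C1=C/CO
F6 | step 8 | (2E)-2-[(2S,4aR,8aS)-2,5,5,8a-tetramethyloctahydronaphthalen-1(2H)-ylidene]acetaldehyde | C[C@H]1CC[C@@H]2C(C)(C)CCC[C@]2(C)/C1=C/C=O
F7 | step 8 | (1E,2S,4aR,8aS)-2,5,5,8a-tetramethyl-1-(prop-2-yn-1-ylidene)decahydronaphthalene | C[C@H]1CC[C@@H]2C(C)(C)CCC[C@]2(C)/C1=C/C#C
F8 | step 2 | methyl 4-[(1S)-2,4-dimethyl-3-oxocyclohex-4-en-1-yl]-4-methylpentanoate | CC1=CC[C@@H](C(C)C1=O)C(C)(C)CCC(=O)OC
F9 | step 2 | (5S)-5-(5-hydroxy-2-methylpentan-2-yl)-2,6-dimethylcyclohex-2-en-1-ol (carbinol epimers) | CC1=CC[C@@H](C(C)C1O)C(C)(C)CCCO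
A1 | alternative 1 | 1-bromo-2,4,5-trimethoxy-3-[(3S,6Z)-3,7,11-trimethyldodeca-6,10-dien-1-yn-1-yl]benzene (Z-dienyne) | CC(C)=CCC/C(C)=C\CC[C@H](C)C#Cc1c(OC)c(OC)cc(Br)c1OC
A2 | alternative 1 | (5-bromo-2,3,6-trimethoxyphenyl)[cis-fused 2,5,5,8a-tetramethyldecahydronaphthalen-1-yl]methanone (C5, C8, C10 as in the target) | C[C@H]1CC[C@@H]2C(C)(C)CCC[C@]2(C)[C@@H]1C(=O)c1c(OC)c(OC)cc(Br)c1OC
A3 | alternative 2 | 2,6-dimethyl-1,4-benzoquinone | CC1=CC(=O)C=C(C)C1=O
A4 | alternative 2 | 4-methylpenta-1,3-diene | CC(C)=CC=C
A5 | alternative 2 | cis-fused 2,5,5,8a-tetramethyl-4a,5,8,8a-tetrahydronaphthalene-1,4-dione (C5 and C10 as in the target) | CC1=CC(=O)[C@@H]2C(C)(C)C=CC[C@]2(C)C1=O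
A6 | alternative 3 | 4-bromo-3-methoxy-2-(trimethylsilyl)phenyl trifluoromethanesulfonate | COc1c(Br)ccc(OS(=O)(=O)C(F)(F)F)c1[Si](C)(C)C
A7 | alternative 3 | (2S,4aR,8aS)-2,5,5,8a-tetramethyldecahydronaphthalene-1-carbaldehyde (C9 unassigned) | C[C@H]1CC[C@@H]2C(C)(C)CCC[C@]2(C)C1C=O
A8 | alternative 3 | 4-bromo-3-methoxy-2-{(E)-[(2S,4aR,8aS)-2,5,5,8a-tetramethyloctahydronaphthalen-1(2H)-ylidene]methyl}phenol | C[C@H]1CC[C@@H]2C(C)(C)CCC[C@]2(C)/C1=C/c1c(O)ccc(Br)c1OC
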